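**Retrosynthetic overview**

1. The target is taken back to its 7-O-benzyl ether; hydrogenolysis of that ether is the last step.
2. Ring C is cut at C4a–C4, C4–C3 and O1–C2, giving a 2-iodoresorcinol (ring A), carbon monoxide (C4) and 3,4,5-trimethoxyphenylacetylene (C3, C2, ring B), which are joined in one palladium-catalysed carbonylative annulation.
3. Feature used: in ring A, C4a is the only carbon without oxygen, and both its neighbours, C5 (OH) and C8a (O1), carry oxygen. In the iodoresorcinol these two hydroxyls are mirror images across the C4a···C7 axis, so closure through either gives the same flavone and the other becomes the 5-OH; the benzyl group marks O7.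
4. The iodoresorcinol is made from syringol by O-benzylation, dibromination, borylation–oxidation of both C–Br bonds, and iodination of the last free ring carbon.
5. Ring order: rings A and B are bought as benzene rings; ring C is the only ring formed (step 5).

Key step: step 5

Remark: alkyne 8 is taken as purchased. The E geometry drawn for the transient enaminone 11 is an assumption without consequence, because it is lost on ring closure.

**Route**

Step 1
Reactants: 1 syringol (2,6-dimethoxyphenol); 2 benzyl bromide
Product: 3 2-(benzyloxy)-1,3-dimethoxybenzene
Conditions: BnBr, K2CO3, DMF, 60 °C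
Reagents that add atoms: benzyl bromide (2), BrCc1ccccc1
Why: Williamson ether synthesis: the phenoxide of 1 displaces bromide from the primary benzylic halide in an SN2 reaction, and the flanking methoxy groups slow but do not prevent O-alkylation in DMF.

Step 2
Reactants: 3 2-(benzyloxy)-1,3-dimethoxybenzene
Product: 4 3-(benzyloxy)-1,5-dibromo-2,4-dimethoxybenzene
Conditions: NBS (2.1 equiv), MeCN, 0 °C to rt, dark
Reagents that add atoms: N-bromosuccinimide, O=C1CCC(=O)N1Br
Why: Electrophilic aromatic bromination: each of the two equivalent positions attacked is ortho to one methoxy group and para to the other, whereas the remaining position is para only to the benzyloxy group that is twisted out of conjugation by its two ortho neighbours, so the 1,5-dibromide should form as the bromination pattern of 1,2,3-trialkoxybenzenes predicts.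

Step 3
Reactants: 4 3-(benzyloxy)-1,5-dibromo-2,4-dimethoxybenzene
Product: 6 5-(benzyloxy)-4,6-dimethoxybenzene-1,3-diol, via bis(pinacol boronate) 5 (not isolated)
Conditions: B2pin2 (2.6 equiv), PdCl2(dppf) (5 mol%; dppf = 1,1'-bis(diphenylphosphino)ferrocene), KOAc, 1,4-dioxane, 90 °C, argon; Celite filtration, then 30% aq. H2O2 (excess), aq. NaOH, THF, 0 °C
Reagents that add atoms: bis(pinacolato)diboron, CC1(C)OB(OC1(C)C)B1OC(C)(C)C(C)(C)O1 (its boron stays only in 5); hydrogen peroxide, OO (supplies the two new phenolic oxygens of 6)
Why: Miyaura borylation of both C–Br bonds followed by peroxide oxidation (1,2-shift of the aryl group from boron to oxygen) replaces each bromine by hydroxyl at the same carbon, and the benzyl and methyl ethers are inert to both operations.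

Step 4
Reactants: 6 5-(benzyloxy)-4,6-dimethoxybenzene-1,3-diol
Product: 7 5-(benzyloxy)-2-iodo-4,6-dimethoxybenzene-1,3-diol
Conditions: NIS (1.0 equiv), MeCN, 0 °C, dark
Reagents that add atoms: N-iodosuccinimide, O=C1CCC(=O)N1I
Why: Electrophilic aromatic iodination: the only ring C–H left lies ortho to both hydroxyls of the resorcinol and is strongly activated, so one equivalent of NIS should iodinate it without acid catalysis.

Step 5
Reactants: 7 5-(benzyloxy)-2-iodo-4,6-dimethoxybenzene-1,3-diol; 8 5-ethynyl-1,2,3-trimethoxybenzene (1.5 equiv); 9 carbon monoxide
Product: 12 7-(benzyloxy)-5-hydroxy-6,8-dimethoxy-2-(3,4,5-trimethoxyphenyl)-4H-chromen-4-one, via ynone 10 (not isolated), via diethylaminoenone 11 (not isolated)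
Conditions: PdCl2(PPh3)2 (5 mol%), CO (20 bar), Et2NH, 120 °C, autoclave
Reagents that add atoms: carbon monoxide (9), [C-]#[O+]; 5-ethynyl-1,2,3-trimethoxybenzene (8), C#Cc1cc(OC)c(OC)c(OC)c1 (diethylamine, CCNCC, is taken up in 11 and released again)
Why: PdCl2(PPh3)2 is reduced in the amine/CO medium to zerovalent palladium, which inserts into the C–I bond of 7; CO insertion gives the aroylpalladium iodide, and copper-free coupling with the amine-activated terminal alkyne 8 followed by reductive elimination delivers ynone 10 (bonds C4a–C4 and C4–C3). Diethylamine then adds to the ynone β-carbon to give enaminone 11, and an ortho hydroxyl attacks that same carbon (future C2) and expels diethylamine, forming O1–C2 and closing ring C in a 6-endo addition–elimination. The closest known reaction type is the palladium-catalysed carbonylative annulation of ortho-iodophenols with terminal arylacetylenes to flavones in secondary amines. No stereocentre is formed. The step needs chemoselectivity for CO insertion over direct alkyne coupling (which would lead to a 2-arylbenzofuran) and for 6-endo over 5-exo closure (aurone); CO pressure without a copper co-catalyst favours the former, and the enaminone, whose β-carbon is the only electrophilic site offered to the phenol, secures the latter. Regiochemistry is not an issue, because the two hydroxyls flanking the C–I bond of 7 are related by the mirror plane through C2 and C5 of the arene, so either closes to the same flavone and the other is left as the hydrogen-bonded 5-OH.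

Step 6
Reactants: 12 7-(benzyloxy)-5-hydroxy-6,8-dimethoxy-2-(3,4,5-trimethoxyphenyl)-4H-chromen-4-one
Product: 13 5,7-dihydroxy-6,8,3',4',5'-pentamethoxyflavone
Conditions: H2 (1 atm), palladium on carbon (Pd/C, 10%), EtOAc–MeOH, rt
Reagents that add atoms: none
Why: Catalytic hydrogenolysis of the benzylic C–O bond on palladium frees the 7-OH, while the aryl methyl ethers and the vinylogous-ester C2–C3 double bond of the flavone are normally untouched at 1 atm and room temperature.

**Compound list**

1 | syringol (2,6-dimethoxyphenol) | COc1cccc(OC)c1O | starting material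
2 | benzyl bromide | BrCc1ccccc1 | starting material
3 | 2-(benzyloxy)-1,3-dimethoxybenzene | COc1cccc(OC)c1OCc1ccccc1 | intermediate
4 | 3-(benzyloxy)-1,5-dibromo-2,4-dimethoxybenzene | COc1c(Br)cc(Br)c(OC)c1OCc1ccccc1 | intermediate
5 | 2,2'-[5-(benzyloxy)-4,6-dimethoxy-1,3-phenylene]bis(4,4,5,5-tetramethyl-1,3,2-dioxaborolane) | COc1c(B2OC(C)(C)C(C)(C)O2)cc(B2OC(C)(C)C(C)(C)O2)c(OC)c1OCc1ccccc1 | intermediate (not isolated)
6 | 5-(benzyloxy)-4,6-dimethoxybenzene-1,3-diol | COc1c(O)cc(O)c(OC)c1OCc1ccccc1 | intermediate
7 | 5-(benzyloxy)-2-iodo-4,6-dimethoxybenzene-1,3-diol | COc1c(O)c(I)c(O)c(OC)c1OCc1ccccc1 | intermediate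
8 | 5-ethynyl-1,2,3-trimethoxybenzene | C#Cc1cc(OC)c(OC)c(OC)c1 | starting material
9 | carbon monoxide | [C-]#[O+] | starting material
10 | 1-[4-(benzyloxy)-2,6-dihydroxy-3,5-dimethoxyphenyl]-3-(3,4,5-trimethoxyphenyl)prop-2-yn-1-one | COc1cc(C#CC(=O)c2c(O)c(OC)c(OCc3ccccc3)c(OC)c2O)cc(OC)c1OC | intermediate (not isolated)
11 | (E)-1-[4-(benzyloxy)-2,6-dihydroxy-3,5-dimethoxyphenyl]-3-(diethylamino)-3-(3,4,5-trimethoxyphenyl)prop-2-en-1-one | CCN(CC)/C(=C/C(=O)c1c(O)c(OC)c(OCc2ccccc2)c(OC)c1O)c1cc(OC)c(OC)c(OC)c1 | intermediate (not isolated)
12 | 7-(benzyloxy)-5-hydroxy-6,8-dimethoxy-2-(3,4,5-trimethoxyphenyl)-4H-chromen-4-one | COc1cc(-c2cc(=O)c3c(O)c(OC)c(OCc4ccccc4)c(OC)c3o2)cc(OC)c1OC | intermediate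
13 | 5,7-dihydroxy-6,8,3',4',5'-pentamethoxyflavone | COc1cc(-c2cc(=O)c3c(O)c(OC)c(O)c(OC)c3o2)cc(OC)c1OC | target

**Step count**

Total steps: 6. Longest linear sequence: 6 steps (syringol 1 to target 13); alkyne 8 and carbon monoxide 9 enter at step 5.

**Steps most likely to fail**

Step 5 (key step). The C–I bond of 7 sits on a very electron-rich ring between two hydroxyls that are partly ionised in the amine, so oxidative addition may be slow and reductive loss of iodine may compete. Direct alkyne coupling without CO uptake (leading on to a benzofuran), capture of the aroylpalladium by diethylamine as an amide, and 5-exo closure are the other ways the step may leak. The fallback keeps the same symmetry argument but replaces palladium chemistry by chalcone chemistry. It sets out from resorcinol 6 (step 4 is skipped) and comes back to the route at 12. C-Acetylation of 6 with acetic anhydride and BF3·OEt2 at the carbon between the two hydroxyls should give 1-[4-(benzyloxy)-2,6-dihydroxy-3,5-dimethoxyphenyl]ethan-1-one F1. Claisen–Schmidt condensation of this ketone with commercial 3,4,5-trimethoxybenzaldehyde (KOH, EtOH) should give (E)-1-[4-(benzyloxy)-2,6-dihydroxy-3,5-dimethoxyphenyl]-3-(3,4,5-trimethoxyphenyl)prop-2-en-1-one F2. Oxidative cyclisation of the chalcone with catalytic I2 in DMSO at 120 °C should then close ring C through either equivalent hydroxyl and deliver 12.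

Step 3. The second borylation may stall, and protodebromination or protodeboronation would give mono-oxygenated material; the electron-rich resorcinol may also be over-oxidised in alkaline peroxide. The fallback sets out from dibromide 4 and returns at 6. It is a direct palladium-catalysed hydroxylation of both C–Br bonds with KOH (Pd2(dba)3, tBuXPhos, 1,4-dioxane–water, 100 °C, argon, then acidification), a C–O coupling that avoids boron intermediates and peroxide altogether (no new compound, F0).

Step 6. Hydrogen may add to the C2–C3 double bond of the flavone, or the catalyst may be poisoned by traces of iodide or phosphine carried over from step 5, leaving the benzyl ether in place. The fallback sets out from 12 and arrives at 13. It is a non-reductive, Lewis-acid cleavage of the benzyl ether with BCl3 in the presence of pentamethylbenzene as cation scavenger (CH2Cl2, −78 °C), conditions under which aryl methyl ethers are expected to survive (no new compound, F0).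

**Further compounds**

F1 | step 5 | 1-[4-(benzyloxy)-2,6-dihydroxy-3,5-dimethoxyphenyl]ethan-1-one | CC(=O)c1c(O)c(OC)c(OCc2ccccc2)c(OC)c1O
F2 | step 5 | (E)-1-[4-(benzyloxy)-2,6-dihydroxy-3,5-dimethoxyphenyl]-3-(3,4,5-trimethoxyphenyl)prop-2-en-1-one | COc1cc(/C=C/C(=O)c2c(O)c(OC)c(OCc3ccccc3)c(OC)c2O)cc(OC)c1OC
F0 | step 3 | none | none
F0 | step 6 | none | none
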